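**Retrosynthetic overview**
1. The C1–O ester bond is cut last: (1R,2Z,6Z,10S)-dienol 22 plus O-silylated vanillic acid 25 (from vanillic acid 23).
2. The plan rests on the C6=C7 trisubstituted alkene of the cyclodeca-2,6-diene ring (C1 ester carbinol, C2=C3(Me), C4, C5, C6=C7(Me), C8, C9, C10 isopropyl). It lies away from both stereocentres (C1, C10), so the ring is opened there to keto-aldehyde 19, and the C7(Me)–C8–C9–C10(iPr) part is the ring-cleavage fragment of (R)-limonene.
3. In the chain, C4–C5 comes from alkylating tert-butyl acetate with allylic bromide 15, the (Z)-C2=C3 alkene from butenolide 11 (Still–Gennari olefination, lactonisation, reduction), and the C1–O bond from L-proline α-aminoxylation of aldehyde 6.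
4. Aldehyde 6 comes from (R)-limonene by selective hydrogenation, ozonolysis to keto ester 4, ketalisation and partial reduction; the ketone stays masked as a dioxolane until just before ring closure.
5. Ring order: only one ring of the target is built, the ten-membered carbocycle in step 14; the dioxolane and butenolide rings are temporary.

Key step: step 14

Remark on the chemistry: the isopropyl-bearing carbon is R in compounds 1–6 and S from compound 8 on only because its neighbour gains oxygen (no bond to it is made or broken); L-proline catalyst control is assumed to outweigh the bias of that neighbouring centre in step 5.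

**Route**

Step 1
Reactants: 1 (R)-(+)-limonene
Product: 2 (4R)-1-methyl-4-(propan-2-yl)cyclohex-1-ene [(R)-p-menth-1-ene]
Conditions: H2 (1 atm), RhCl(PPh3)3 (cat.), toluene/EtOH, rt, stopped after 1 equiv H2
Reagents that add atoms: none
Why: Homogeneous hydrogenation with Wilkinson's catalyst should reduce the unhindered 1,1-disubstituted isopropenyl alkene much faster than the trisubstituted ring alkene, leaving the C4 stereocentre untouched.

Step 2
Reactants: 2 (R)-p-menth-1-ene
Product: 4 methyl (3R)-6-oxo-3-(propan-2-yl)heptanoate, via methoxy hydroperoxide 3 (not isolated)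
Conditions: O3, CH2Cl2/MeOH (5:1), NaHCO3, −78 °C; then Ac2O, Et3N, CH2Cl2, 0 °C to rt
Reagents that add atoms: ozone, O=[O+][O-]; methanol, CO
Why: In this Criegee ozonolysis with dehydrating work-up the primary ozonide should cleave to the methyl ketone and the carbonyl oxide of the former CH carbon, methanol traps the latter as 3, and acylation–elimination of the hydroperoxide gives the methyl ester, so the two chain ends leave at different oxidation levels.

Step 3
Reactants: 4 methyl (3R)-6-oxo-3-(propan-2-yl)heptanoate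
Product: 5 methyl (3R)-5-(2-methyl-1,3-dioxolan-2-yl)-3-(propan-2-yl)pentanoate
Conditions: ethylene glycol, PPTS (cat.), benzene, reflux, Dean–Stark
Reagents that add atoms: ethylene glycol, OCCO
Why: Acid-catalysed ketalisation with azeotropic water removal masks the only ketone as a 1,3-dioxolane, which should then survive the enamine, hydride and enolate steps, while the methyl ester is unaffected.

Step 4
Reactants: 5 methyl (3R)-5-(2-methyl-1,3-dioxolan-2-yl)-3-(propan-2-yl)pentanoate
Product: 6 (3R)-5-(2-methyl-1,3-dioxolan-2-yl)-3-(propan-2-yl)pentanal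
Conditions: DIBAL-H (1.1 equiv), CH2Cl2, −78 °C; MeOH quench, aq. Rochelle salt
Reagents that add atoms: none
Why: DIBAL-H partial reduction of a methyl ester at −78 °C stops at the aluminium hemiacetal, which releases the aldehyde on work-up, and the ketal is inert to hydride.

Step 5
Reactants: 6 (3R)-5-(2-methyl-1,3-dioxolan-2-yl)-3-(propan-2-yl)pentanal; 7 ethyl 2-[bis(2,2,2-trifluoroethoxy)phosphoryl]propanoate
Product: 9 ethyl (2Z,4R,5S)-4-(anilinooxy)-2-methyl-7-(2-methyl-1,3-dioxolan-2-yl)-5-(propan-2-yl)hept-2-enoate, via α-anilinooxy aldehyde 8 (not isolated)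
Conditions: PhNO (1.05 equiv), L-proline (20 mol%), CHCl3, 4 °C; cold pH 7 wash, solvent switch to THF; then added to 7 (1.5 equiv), KHMDS (1.45 equiv), 18-crown-6, THF, −78 °C
Reagents that add atoms: nitrosobenzene, O=Nc1ccccc1
Why: Proline-catalysed α-aminoxylation (enamine catalysis, O-selective attack on nitrosobenzene directed by the proline carboxylic acid) should set the (2R) centre under catalyst control, and Still–Gennari olefination of the crude aldehyde at −78 °C should give the (Z)-trisubstituted enoate under kinetic control.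

Step 6
Reactants: 9 ethyl (2Z,4R,5S)-4-(anilinooxy)-2-methyl-7-(2-methyl-1,3-dioxolan-2-yl)-5-(propan-2-yl)hept-2-enoate
Product: 11 (5R)-3-methyl-5-[(3S)-4-methyl-1-(2-methyl-1,3-dioxolan-2-yl)pentan-3-yl]furan-2(5H)-one, via hydroxy ester 10 (not isolated)
Conditions: Zn dust, AcOH/THF (1:4), rt, short contact; filter, concentrate; then PPTS (cat.), toluene, 60 °C
Reagents that add atoms: none
Why: Zinc in acetic acid reductively cleaves the weak N–O bond, and the freed C4 hydroxyl, held cis to the ester by the (Z)-alkene, lactonises to the butenolide without touching the carbinol centre, while any (E)-ester cannot cyclise and is removed here.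

Step 7
Reactants: 11 (5R)-3-methyl-5-[(3S)-4-methyl-1-(2-methyl-1,3-dioxolan-2-yl)pentan-3-yl]furan-2(5H)-one
Product: 12 (2Z,4R,5S)-2-methyl-7-(2-methyl-1,3-dioxolan-2-yl)-5-(propan-2-yl)hept-2-ene-1,4-diol
Conditions: DIBAL-H (4 equiv), CH2Cl2, −78 to 0 °C; aq. Rochelle salt
Reagents that add atoms: none
Why: Excess DIBAL-H reduces the butenolide through the lactol by 1,2-hydride delivery only, so the cis geometry enforced by the lactone ring is carried into a geometrically pure (Z)-2-ene-1,4-diol.

Step 8
Reactants: 12 (2Z,4R,5S)-2-methyl-7-(2-methyl-1,3-dioxolan-2-yl)-5-(propan-2-yl)hept-2-ene-1,4-diol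
Product: 13 (2Z,4R,5S)-1,4-bis[(tert-butyldimethylsilyl)oxy]-2-methyl-7-(2-methyl-1,3-dioxolan-2-yl)-5-(propan-2-yl)hept-2-ene
Conditions: TBSCl (3 equiv), imidazole, DMAP (cat.), DMF, rt to 40 °C
Reagents that add atoms: tert-butyldimethylsilyl chloride, CC(C)(C)[Si](C)(C)Cl
Why: Silyl ether formation with TBSCl/imidazole (DMAP for the hindered secondary hydroxyl) caps both hydroxyls under basic conditions that the dioxolane and the acid-sensitive enediol tolerate.

Step 9
Reactants: 13 (2Z,4R,5S)-1,4-bis[(tert-butyldimethylsilyl)oxy]-2-methyl-7-(2-methyl-1,3-dioxolan-2-yl)-5-(propan-2-yl)hept-2-ene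
Product: 14 (2Z,4R,5S)-4-[(tert-butyldimethylsilyl)oxy]-2-methyl-7-(2-methyl-1,3-dioxolan-2-yl)-5-(propan-2-yl)hept-2-en-1-ol
Conditions: HF·pyridine, pyridine, THF, 0 °C
Reagents that add atoms: none
Why: Buffered HF·pyridine should cleave the unhindered primary TBS ether far faster than the secondary one flanked by the isopropyl-bearing carbon (selective desilylation), and the pyridine buffer spares the dioxolane.

Step 10
Reactants: 14 (2Z,4R,5S)-4-[(tert-butyldimethylsilyl)oxy]-2-methyl-7-(2-methyl-1,3-dioxolan-2-yl)-5-(propan-2-yl)hept-2-en-1-ol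
Product: 15 (2Z,4R,5S)-1-bromo-4-[(tert-butyldimethylsilyl)oxy]-2-methyl-7-(2-methyl-1,3-dioxolan-2-yl)-5-(propan-2-yl)hept-2-ene
Conditions: CBr4, PPh3, 2,6-lutidine, CH2Cl2, −20 to 0 °C; used at once
Reagents that add atoms: carbon tetrabromide, BrC(Br)(Br)Br
Why: Appel bromination replaces the primary allylic hydroxyl by SN2 displacement of the oxyphosphonium ion under near-neutral conditions, without allylic transposition or loss of Z geometry.

Step 11
Reactants: 15 (2Z,4R,5S)-1-bromo-4-[(tert-butyldimethylsilyl)oxy]-2-methyl-7-(2-methyl-1,3-dioxolan-2-yl)-5-(propan-2-yl)hept-2-ene; 16 tert-butyl acetate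
Product: 17 tert-butyl (4Z,6R,7S)-6-[(tert-butyldimethylsilyl)oxy]-4-methyl-9-(2-methyl-1,3-dioxolan-2-yl)-7-(propan-2-yl)non-4-enoate
Conditions: 16, LDA, THF, −78 °C; then 15, DMPU, −78 to −30 °C
Reagents that add atoms: none
Why: Ester enolate alkylation of the lithium enolate of tert-butyl acetate with the primary allylic bromide should go by SN2 at the CH2 end, the SN2′ position being a hindered carbon next to the silyloxy centre, and adds ring carbons C5 and C6.

Step 12
Reactants: 17 tert-butyl (4Z,6R,7S)-6-[(tert-butyldimethylsilyl)oxy]-4-methyl-9-(2-methyl-1,3-dioxolan-2-yl)-7-(propan-2-yl)non-4-enoate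
Product: 18 (4Z,6R,7S)-6-[(tert-butyldimethylsilyl)oxy]-4-methyl-9-(2-methyl-1,3-dioxolan-2-yl)-7-(propan-2-yl)non-4-enal
Conditions: DIBAL-H (1.2 equiv), CH2Cl2, −78 °C; MeOH quench at −78 °C, aq. Rochelle salt
Reagents that add atoms: none
Why: DIBAL-H partial reduction at −78 °C, where the bulky tert-butoxy aluminium hemiacetal persists until the quench, should give the aldehyde, with ketal and silyl ether inert.

Step 13
Reactants: 18 (4Z,6R,7S)-6-[(tert-butyldimethylsilyl)oxy]-4-methyl-9-(2-methyl-1,3-dioxolan-2-yl)-7-(propan-2-yl)non-4-enal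
Product: 19 (4Z,6R,7S)-6-[(tert-butyldimethylsilyl)oxy]-4-methyl-10-oxo-7-(propan-2-yl)undec-4-enal
Conditions: PPTS (0.2 equiv), acetone/H2O (10:1), 50 °C
Reagents that add atoms: water, O
Why: Mild acid-catalysed ketal hydrolysis in wet acetone should free the methyl ketone while the hindered secondary TBS ether survives and neither stereocentre is α to a carbonyl.

Step 14
Reactants: 19 (4Z,6R,7S)-6-[(tert-butyldimethylsilyl)oxy]-4-methyl-10-oxo-7-(propan-2-yl)undec-4-enal
Product: 21 tert-butyl{[(1R,2Z,6Z,10S)-3,7-dimethyl-10-(propan-2-yl)cyclodeca-2,6-dien-1-yl]oxy}dimethylsilane, via titanium pinacolate 20 (not isolated)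
Conditions: TiCl3(DME)1.5 (ca. 8 equiv), Zn–Cu couple (ca. 25 equiv), DME, reflux 2 h; then 19 in DME by syringe pump over ca. 30 h at reflux (final ≤5 mM); pentane, Florisil filtration
Reagents that add atoms: titanium(III) chloride–DME complex, Cl[Ti](Cl)Cl (titanium of intermediate 20 only; nothing from it stays in 21)
Why: Low-valent titanium made from TiCl3 and Zn–Cu transfers one electron to the aldehyde (ring C6) and to the methyl ketone (ring C7), the two ketyls combine to the titanium pinacolate 20, and at reflux the diolate loses both C–O bonds to titanium oxide, leaving C6=C7. The closest known reaction is the intramolecular McMurry keto-aldehyde coupling under slow-addition high dilution, as used for ten- and eleven-membered germacrane- and humulene-type dienes. The ten-membered carbocycle closes by head-to-head ketyl–ketyl coupling of the two chain ends held on the same titanium surface, a template pinacol-type closure between two carbons of like polarity and not a polar exo or endo cyclisation. No lasting stereocentre is formed: the two carbinol carbons of 20 become sp2, and C1 and C10 are not enolisable and sit away from the reacting carbons, so they should pass through unchanged. The step needs ring closure over oligomerisation (secured by pseudo-dilution), Z geometry at C6=C7 (the deoxygenation is not stereospecific, so Z is expected only from the lower strain of the cis-diolate and of the (Z,Z)-cyclodeca-1,5-diene, the C2=C3 alkene being already fixed as Z), and survival of the allylic C1–O bond (helped by the bulky, poorly coordinating TBS group). Any 6E isomer should be separable on AgNO3-impregnated silica.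

Step 15
Reactants: 21 tert-butyl{[(1R,2Z,6Z,10S)-3,7-dimethyl-10-(propan-2-yl)cyclodeca-2,6-dien-1-yl]oxy}dimethylsilane
Product: 22 (1R,2Z,6Z,10S)-3,7-dimethyl-10-(propan-2-yl)cyclodeca-2,6-dien-1-ol
Conditions: TBAF, THF, rt to 45 °C
Reagents that add atoms: none
Why: Fluoride-mediated desilylation, driven by Si–F bond formation, frees the C1 hydroxyl under non-acidic conditions that avoid transannular cyclisation of the cyclodecadiene.

Step 16
Reactants: 23 vanillic acid
Product: 25 4-[(tert-butyldimethylsilyl)oxy]-3-methoxybenzoic acid, via bis-silylated vanillate 24 (not isolated)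
Conditions: TBSCl (2.4 equiv), imidazole, DMF, rt; then AcOH/THF/H2O (3:1:1), rt
Reagents that add atoms: tert-butyldimethylsilyl chloride, CC(C)(C)[Si](C)(C)Cl
Why: Silylation of both phenol and acid followed by selective hydrolysis of the labile silyl ester in aqueous acetic acid should leave the more robust aryl silyl ether in place.

Step 17
Reactants: 25 4-[(tert-butyldimethylsilyl)oxy]-3-methoxybenzoic acid; 22 (1R,2Z,6Z,10S)-3,7-dimethyl-10-(propan-2-yl)cyclodeca-2,6-dien-1-ol
Product: 27 (1R,2Z,6Z,10S)-3,7-dimethyl-10-(propan-2-yl)cyclodeca-2,6-dien-1-yl 4-[(tert-butyldimethylsilyl)oxy]-3-methoxybenzoate, via acid chloride 26 (not isolated)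
Conditions: 25, (COCl)2, DMF (cat.), CH2Cl2, 0 °C to rt, evaporate; then 22, Et3N, DMAP, CH2Cl2, 0 °C to rt
Reagents that add atoms: oxalyl chloride, ClC(=O)C(=O)Cl (chlorine of intermediate 26 only)
Why: Acid chloride formation by Vilsmeier activation and DMAP-catalysed acylation through the acylpyridinium ion should esterify the hindered secondary allylic alcohol with retention at C1, since the C1–O bond is not broken.

Step 18
Reactants: 27 (1R,2Z,6Z,10S)-3,7-dimethyl-10-(propan-2-yl)cyclodeca-2,6-dien-1-yl 4-[(tert-butyldimethylsilyl)oxy]-3-methoxybenzoate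
Product: 28 (1R,2Z,6Z,10S)-3,7-dimethyl-10-(propan-2-yl)cyclodeca-2,6-dien-1-yl 4-hydroxy-3-methoxybenzoate (CNP0306317.1)
Conditions: TBAF (1.1 equiv), AcOH (1.2 equiv), THF, 0 °C
Reagents that add atoms: none
Why: Buffered fluoride desilylation cleaves an aryl silyl ether within minutes at 0 °C, far faster than any attack on the benzoate, so the phenol should be released without acyl transfer or elimination.

**Compound list**
1 | (R)-(+)-limonene | CC1=CC[C@@H](CC1)C(C)=C | starting material
2 | (4R)-1-methyl-4-(propan-2-yl)cyclohex-1-ene | CC1=CC[C@@H](CC1)C(C)C | intermediate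
3 | (5R)-7-hydroperoxy-7-methoxy-5-(propan-2-yl)heptan-2-one (C7 epimers) | CC(=O)CC[C@@H](C(C)C)CC(OC)OO | intermediate (not isolated)
4 | methyl (3R)-6-oxo-3-(propan-2-yl)heptanoate | CC(=O)CC[C@@H](C(C)C)CC(=O)OC | intermediate
5 | methyl (3R)-5-(2-methyl-1,3-dioxolan-2-yl)-3-(propan-2-yl)pentanoate | CC1(OCCO1)CC[C@@H](C(C)C)CC(=O)OC | intermediate
6 | (3R)-5-(2-methyl-1,3-dioxolan-2-yl)-3-(propan-2-yl)pentanal | CC1(OCCO1)CC[C@@H](C(C)C)CC=O | intermediate
7 | ethyl 2-[bis(2,2,2-trifluoroethoxy)phosphoryl]propanoate | CCOC(=O)C(C)P(=O)(OCC(F)(F)F)OCC(F)(F)F | starting material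
8 | (2R,3S)-2-(anilinooxy)-5-(2-methyl-1,3-dioxolan-2-yl)-3-(propan-2-yl)pentanal | CC1(OCCO1)CC[C@@H](C(C)C)[C@@H](ONc1ccccc1)C=O | intermediate (not isolated)
9 | ethyl (2Z,4R,5S)-4-(anilinooxy)-2-methyl-7-(2-methyl-1,3-dioxolan-2-yl)-5-(propan-2-yl)hept-2-enoate | CC1(OCCO1)CC[C@@H](C(C)C)[C@@H](ONc1ccccc1)/C=C(/C)C(=O)OCC | intermediate
10 | ethyl (2Z,4R,5S)-4-hydroxy-2-methyl-7-(2-methyl-1,3-dioxolan-2-yl)-5-(propan-2-yl)hept-2-enoate | CC1(OCCO1)CC[C@@H](C(C)C)[C@@H](O)/C=C(/C)C(=O)OCC | intermediate (not isolated)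
11 | (5R)-3-methyl-5-[(3S)-4-methyl-1-(2-methyl-1,3-dioxolan-2-yl)pentan-3-yl]furan-2(5H)-one | CC1(OCCO1)CC[C@@H](C(C)C)[C@H]1OC(=O)C(C)=C1 | intermediate
12 | (2Z,4R,5S)-2-methyl-7-(2-methyl-1,3-dioxolan-2-yl)-5-(propan-2-yl)hept-2-ene-1,4-diol | CC1(OCCO1)CC[C@@H](C(C)C)[C@@H](O)/C=C(/C)CO | intermediate
13 | (2Z,4R,5S)-1,4-bis[(tert-butyldimethylsilyl)oxy]-2-methyl-7-(2-methyl-1,3-dioxolan-2-yl)-5-(propan-2-yl)hept-2-ene | CC1(OCCO1)CC[C@@H](C(C)C)[C@@H](O[Si](C)(C)C(C)(C)C)/C=C(/C)CO[Si](C)(C)C(C)(C)C | intermediate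
14 | (2Z,4R,5S)-4-[(tert-butyldimethylsilyl)oxy]-2-methyl-7-(2-methyl-1,3-dioxolan-2-yl)-5-(propan-2-yl)hept-2-en-1-ol | CC1(OCCO1)CC[C@@H](C(C)C)[C@@H](O[Si](C)(C)C(C)(C)C)/C=C(/C)CO | intermediate
15 | (2Z,4R,5S)-1-bromo-4-[(tert-butyldimethylsilyl)oxy]-2-methyl-7-(2-methyl-1,3-dioxolan-2-yl)-5-(propan-2-yl)hept-2-ene | CC1(OCCO1)CC[C@@H](C(C)C)[C@@H](O[Si](C)(C)C(C)(C)C)/C=C(/C)CBr | intermediate
16 | tert-butyl acetate | CC(=O)OC(C)(C)C | starting material
17 | tert-butyl (4Z,6R,7S)-6-[(tert-butyldimethylsilyl)oxy]-4-methyl-9-(2-methyl-1,3-dioxolan-2-yl)-7-(propan-2-yl)non-4-enoate | CC1(OCCO1)CC[C@@H](C(C)C)[C@@H](O[Si](C)(C)C(C)(C)C)/C=C(/C)CCC(=O)OC(C)(C)C | intermediate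
18 | (4Z,6R,7S)-6-[(tert-butyldimethylsilyl)oxy]-4-methyl-9-(2-methyl-1,3-dioxolan-2-yl)-7-(propan-2-yl)non-4-enal | CC1(OCCO1)CC[C@@H](C(C)C)[C@@H](O[Si](C)(C)C(C)(C)C)/C=C(/C)CCC=O | intermediate
19 | (4Z,6R,7S)-6-[(tert-butyldimethylsilyl)oxy]-4-methyl-10-oxo-7-(propan-2-yl)undec-4-enal | CC(=O)CC[C@@H](C(C)C)[C@@H](O[Si](C)(C)C(C)(C)C)/C=C(/C)CCC=O | intermediate
20 | titanium pinacolate of the closed ring, drawn as a monomeric titanium 6,7-diolate (configuration at C6 and C7 not defined) | CC(C)(C)[Si](C)(C)O[C@H]1/C=C(/C)CCC2O[Ti]OC2(C)CC[C@H]1C(C)C | intermediate (not isolated)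
21 | tert-butyl{[(1R,2Z,6Z,10S)-3,7-dimethyl-10-(propan-2-yl)cyclodeca-2,6-dien-1-yl]oxy}dimethylsilane | CC(C)(C)[Si](C)(C)O[C@H]1/C=C(/C)CC/C=C(/C)CC[C@H]1C(C)C | intermediate
22 | (1R,2Z,6Z,10S)-3,7-dimethyl-10-(propan-2-yl)cyclodeca-2,6-dien-1-ol | O[C@H]1/C=C(/C)CC/C=C(/C)CC[C@H]1C(C)C | intermediate
23 | vanillic acid | COc1cc(C(=O)O)ccc1O | starting material
24 | tert-butyldimethylsilyl 4-[(tert-butyldimethylsilyl)oxy]-3-methoxybenzoate | COc1cc(C(=O)O[Si](C)(C)C(C)(C)C)ccc1O[Si](C)(C)C(C)(C)C | intermediate (not isolated)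
25 | 4-[(tert-butyldimethylsilyl)oxy]-3-methoxybenzoic acid | COc1cc(C(=O)O)ccc1O[Si](C)(C)C(C)(C)C | intermediate
26 | 4-[(tert-butyldimethylsilyl)oxy]-3-methoxybenzoyl chloride | COc1cc(C(Cl)=O)ccc1O[Si](C)(C)C(C)(C)C | intermediate (not isolated)
27 | (1R,2Z,6Z,10S)-3,7-dimethyl-10-(propan-2-yl)cyclodeca-2,6-dien-1-yl 4-[(tert-butyldimethylsilyl)oxy]-3-methoxybenzoate | COc1cc(C(=O)O[C@H]2/C=C(/C)CC/C=C(/C)CC[C@H]2C(C)C)ccc1O[Si](C)(C)C(C)(C)C | intermediate
28 | (1R,2Z,6Z,10S)-3,7-dimethyl-10-(propan-2-yl)cyclodeca-2,6-dien-1-yl 4-hydroxy-3-methoxybenzoate | COc1cc(C(=O)O[C@H]2/C=C(/C)CC/C=C(/C)CC[C@H]2C(C)C)ccc1O | target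

**Step count**
Total: 18 steps. Longest linear sequence: 17 steps (steps 1–15, 17 and 18, from (R)-limonene); step 16 is a one-step side branch.

**Steps most likely to fail**

Step 14 (ring closure). The deoxygenation of the pinacolate is not stereospecific, so a mixture of 6Z and 6E alkenes may form. Low-valent titanium may also reductively cleave the allylic C1–O bond, and intermolecular coupling may compete. The fallback splits bond formation and deoxygenation into stereospecific stages and avoids titanium. It sets out from 19: samarium diiodide (THF, HMPA, high dilution, rt) should effect intramolecular pinacol coupling to the ring 1,2-diol, from which the cis-diol F1 is separated (either cis isomer serves; trans-diols are set aside). Treatment with 1,1'-thiocarbonyldiimidazole (toluene, 90 °C) gives the cyclic thionocarbonate F2. Corey–Winter elimination with 1,3-dimethyl-2-phenyl-1,3,2-diazaphospholidine (40 °C) is a syn cycloelimination, so the cis-fused thionocarbonate can only give the 6Z alkene. The fallback comes back to the route at 21.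

Step 5 (α-aminoxylation and olefination). The C3 centre may oppose the catalyst and lower facial selectivity, the labile α-anilinooxy aldehyde may epimerise or fragment at the N–O bond under the basic olefination, and Z selectivity may erode. The fallback sets out from 5 and installs the oxygen at the ester stage. The potassium enolate (KHMDS, THF, −78 °C) is hydroxylated with the Davis oxaziridine (2-(phenylsulfonyl)-3-phenyloxaziridine) to the α-hydroxy ester F3, whose (2R) epimer is purified by chromatography. Silylation (TBSCl, imidazole, DMF) gives the silyl ether F4, and DIBAL-H at −78 °C gives the configurationally stable α-silyloxy aldehyde F5. Still–Gennari olefination with 7 gives the (Z)-enoate F6, and DIBAL-H reduction of its ester returns to the route at 14. This also bypasses the butenolide and the selective desilylation.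

Step 11 (enolate alkylation). The basic ester enolate may attack in SN2′ fashion or cause 1,4-elimination of HBr from the γ-silyloxy allylic bromide, and the tert-butyl ester may over-reduce in step 12. The fallback sets out from 15 and uses a soft nucleophile: sodium dimethyl malonate (NaH, dimethyl malonate, THF, 0 °C to rt) should give the allylated malonate F7 by clean SN2. Krapcho demethoxycarbonylation (LiCl, wet DMSO, 140 °C) gives the methyl ester F8, whose DIBAL-H reduction at −78 °C is the more reliable ester-to-aldehyde case and returns to the route at 18.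

Further compounds
F1 | step 14 | C1 tert-butyldimethylsilyl ether of (1R,2Z,10S)-3,7-dimethyl-10-(propan-2-yl)cyclodec-2-ene-1,6,7-triol with cis C6/C7 hydroxyls (one cis isomer drawn) | CC(C)(C)[Si](C)(C)O[C@H]1/C=C(/C)CC[C@H](O)[C@](C)(O)CC[C@H]1C(C)C
F2 | step 14 | cyclic 6,7-thionocarbonate of F1 (cis-fused 1,3-dioxolane-2-thione) | CC(C)(C)[Si](C)(C)O[C@H]1/C=C(/C)CC[C@@H]2OC(=S)O[C@]2(C)CC[C@H]1C(C)C
F3 | step 5 | methyl (2R,3S)-2-hydroxy-5-(2-methyl-1,3-dioxolan-2-yl)-3-(propan-2-yl)pentanoate | CC1(OCCO1)CC[C@@H](C(C)C)[C@@H](O)C(=O)OC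
F4 | step 5 | methyl (2R,3S)-2-[(tert-butyldimethylsilyl)oxy]-5-(2-methyl-1,3-dioxolan-2-yl)-3-(propan-2-yl)pentanoate | CC1(OCCO1)CC[C@@H](C(C)C)[C@@H](O[Si](C)(C)C(C)(C)C)C(=O)OC
F5 | step 5 | (2R,3S)-2-[(tert-butyldimethylsilyl)oxy]-5-(2-methyl-1,3-dioxolan-2-yl)-3-(propan-2-yl)pentanal | CC1(OCCO1)CC[C@@H](C(C)C)[C@@H](O[Si](C)(C)C(C)(C)C)C=O
F6 | step 5 | ethyl (2Z,4R,5S)-4-[(tert-butyldimethylsilyl)oxy]-2-methyl-7-(2-methyl-1,3-dioxolan-2-yl)-5-(propan-2-yl)hept-2-enoate | CC1(OCCO1)CC[C@@H](C(C)C)[C@@H](O[Si](C)(C)C(C)(C)C)/C=C(/C)C(=O)OCC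
F7 | step 11 | dimethyl 2-[(2Z,4R,5S)-4-[(tert-butyldimethylsilyl)oxy]-2-methyl-7-(2-methyl-1,3-dioxolan-2-yl)-5-(propan-2-yl)hept-2-en-1-yl]propanedioate | CC1(OCCO1)CC[C@@H](C(C)C)[C@@H](O[Si](C)(C)C(C)(C)C)/C=C(/C)CC(C(=O)OC)C(=O)OC
F8 | step 11 | methyl (4Z,6R,7S)-6-[(tert-butyldimethylsilyl)oxy]-4-methyl-9-(2-methyl-1,3-dioxolan-2-yl)-7-(propan-2-yl)non-4-enoate | CC1(OCCO1)CC[C@@H](C(C)C)[C@@H](O[Si](C)(C)C(C)(C)C)/C=C(/C)CCC(=O)OC
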